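**Retrosynthetic overview**

1. Locants used throughout: ring A (cyclopentane) = C5(OH), C6(H), C7, C8(OH), C9(Me2); ring B (cycloheptanone) = C2(Me), C3, C4, C5, C6, C10(=O), C11(Me); chain C12–C13; butenolide = C14 (β-carbon), C15 (α-CH), C16 (C=O), ring O, C17 (OCH2).
2. The butenolide is made last, at the lactol-ether level, by a formal [4+1] one-carbon annulation: Me3SiC(Li)N2 turns the C14 ketone of an α-(methoxymethoxy) ketone into an alkylidene carbene at C15, which closes the ring by 1,5 insertion into an O–CH2–O C–H bond (C15–C16); acetal oxidation and desilylation finish the target.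
3. Enabling feature: C14 is tied through C13–C12 to the fully substituted C11 of ring B, so the carbocyclic arm offers no 1,5 C–H bond and the only 1,5 C–H bonds are those on the acetal carbon C16; the competing C10 ketone is buried between C11 and the ring-fusion carbon C6.
4. Ring B is closed earlier by ring-closing metathesis (C3=C4) of a diene made by adding a C6-lithiated ring A cyclopentene to an α-quaternary aldehyde (C6–C10); one hydrogenation then sets C6 (trans fusion), saturates C3–C4 and frees the side-chain alcohol.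
5. Ring A comes from 2,2-dimethylcyclopentane-1,3-dione (C8 by CBS desymmetrization, C5 by vinyl addition anti to OTBS); C2/C11 come from (S)-5-(hydroxymethyl)furan-2(5H)-one by cuprate addition and two enolate alkylations, unmasked by zinc fragmentation; ring order: ring A (purchased carbocycle), ring B, butenolide.

Key step: step 22

Remark: 6 and Bu3SnCH2OCH2OMe are taken as purchasable reagents; the sense of induction given for the CBS catalyst in step 9 follows the usual model with the quaternary carbon as the large group.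

**Route**

Step 1
Reactants: 1 (S)-5-(hydroxymethyl)furan-2(5H)-one
Product: 2 (S)-5-(((tert-butyldiphenylsilyl)oxy)methyl)furan-2(5H)-one
Conditions: t-BuPh2SiCl, imidazole, CH2Cl2, 0 °C to rt
Reagents that add atoms: tert-butyl(chloro)diphenylsilane, CC(C)(C)[Si](Cl)(c1ccccc1)c1ccccc1
Why: Standard silylation of the primary alcohol masks the hydroxymethyl group that later becomes the leaving group for the fragmentation in step 8; no stereocenter is touched.

Step 2
Reactants: 2 (S)-5-(((tert-butyldiphenylsilyl)oxy)methyl)furan-2(5H)-one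
Product: 3 (4S,5S)-5-(((tert-butyldiphenylsilyl)oxy)methyl)-4-methyldihydrofuran-2(3H)-one
Conditions: Me2CuLi (from MeLi, CuI), Et2O, −78 to −40 °C; then H2O
Reagents that add atoms: lithium dimethylcuprate, [Li+].C[Cu-]C
Why: Conjugate addition of the Gilman cuprate to the butenolide should occur on the face opposite the C5 silyloxymethyl group, which sets the methyl-bearing carbon (C2 of the target) trans to it.

Step 3
Reactants: 3 (4S,5S)-5-(((tert-butyldiphenylsilyl)oxy)methyl)-4-methyldihydrofuran-2(3H)-one
Product: 5 (3S,4S,5S)-5-(((tert-butyldiphenylsilyl)oxy)methyl)-3,4-dimethyldihydrofuran-2(3H)-one, via lithium enolate 4 (not isolated)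
Conditions: LiN(i-Pr)2, THF, −78 °C; MeI, −78 to −40 °C
Reagents that add atoms: iodomethane, CI
Why: Enolate C-methylation anti to the C4 methyl group installs the future C11 methyl; the configuration of this carbon is erased again when it is enolized in step 4.

Step 4
Reactants: 5 (3S,4S,5S)-5-(((tert-butyldiphenylsilyl)oxy)methyl)-3,4-dimethyldihydrofuran-2(3H)-one; 6 benzyl 3-iodopropyl ether
Product: 8 (3S,4S,5S)-3-(3-(benzyloxy)propyl)-5-(((tert-butyldiphenylsilyl)oxy)methyl)-3,4-dimethyldihydrofuran-2(3H)-one, via lithium enolate 7 (not isolated)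
Conditions: LiN(i-Pr)2, THF, −78 °C; then 6, DMPU, −78 to −20 °C
Reagents that add atoms: none
Why: The tetrasubstituted lactone enolate should be alkylated on the face opposite the adjacent C4 methyl group (1,2-induction in the five-membered ring, which outweighs the more remote C5 substituent), so the quaternary carbon (C11 of the target) forms with the chain trans to that methyl and the two methyl groups cis.

Step 5
Reactants: 8 (3S,4S,5S)-3-(3-(benzyloxy)propyl)-5-(((tert-butyldiphenylsilyl)oxy)methyl)-3,4-dimethyldihydrofuran-2(3H)-one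
Product: 9 (3S,4S,5S)-3-(3-(benzyloxy)propyl)-5-(hydroxymethyl)-3,4-dimethyldihydrofuran-2(3H)-one
Conditions: Bu4NF, THF, 0 °C to rt; then H2O
Reagents that add atoms: none
Why: Fluoride cleaves the Si–O bond selectively; the lactone and the benzyl ether are inert.

Step 6
Reactants: 9 (3S,4S,5S)-3-(3-(benzyloxy)propyl)-5-(hydroxymethyl)-3,4-dimethyldihydrofuran-2(3H)-one
Product: 10 (3S,4S,5S)-3-(3-(benzyloxy)propyl)-5-(iodomethyl)-3,4-dimethyldihydrofuran-2(3H)-one
Conditions: I2, PPh3, imidazole, CH2Cl2, 0 °C to rt
Reagents that add atoms: iodine, II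
Why: Appel-type iodination (Garegg–Samuelsson conditions) of the primary alcohol proceeds by SN2 displacement of the oxyphosphonium group.

Step 7
Reactants: 10 (3S,4S,5S)-3-(3-(benzyloxy)propyl)-5-(iodomethyl)-3,4-dimethyldihydrofuran-2(3H)-one
Product: 11 (3S,4S,5S)-3-(3-(benzyloxy)propyl)-5-(iodomethyl)-3,4-dimethyltetrahydrofuran-2-ol (anomer mixture)
Conditions: i-Bu2AlH, CH2Cl2, −78 °C; then aq. potassium sodium tartrate
Reagents that add atoms: none
Why: Half-reduction of the lactone at −78 °C stops at the tetrahedral aluminate and gives the lactol; the primary iodide and the benzyl ether should not react at this temperature.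

Step 8
Reactants: 11 (3S,4S,5S)-3-(3-(benzyloxy)propyl)-5-(iodomethyl)-3,4-dimethyltetrahydrofuran-2-ol
Product: 12 (2S,3R)-2-(3-(benzyloxy)propyl)-2,3-dimethylpent-4-enal
Conditions: Zn dust, THF/H2O 9:1, 60 °C
Reagents that add atoms: none
Why: Bernet–Vasella-type fragmentation (zinc insertion into C–I, then β-elimination of the ring oxygen) opens the lactol to the aldehyde (C10) and the terminal vinyl group (C3) in one operation, destroys the auxiliary lactone C5 stereocenter and leaves the quaternary/tertiary pair untouched, since the aldehyde has no α-hydrogen.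

Step 9
Reactants: 13 2,2-dimethylcyclopentane-1,3-dione
Product: 14 (R)-3-hydroxy-2,2-dimethylcyclopentan-1-one
Conditions: (S)-2-methyl-CBS-oxazaborolidine (10 mol%), catecholborane (1.0 equiv), CH2Cl2, −78 °C; then H2O
Reagents that add atoms: none
Why: Corey–Bakshi–Shibata reduction desymmetrizes the two homotopic carbonyl groups; with the quaternary carbon as the large substituent the (S)-catalyst is expected to give the (R)-alcohol (C8 of the target), and one equivalent of borane at low temperature limits over-reduction.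

Step 10
Reactants: 14 (R)-3-hydroxy-2,2-dimethylcyclopentan-1-one
Product: 15 (R)-3-((tert-butyldimethylsilyl)oxy)-2,2-dimethylcyclopentan-1-one
Conditions: t-BuMe2SiCl, imidazole, DMF, rt
Reagents that add atoms: tert-butyl(chloro)dimethylsilane, CC(C)(C)[Si](C)(C)Cl
Why: Standard silylation; the bulky silyl ether later shields one face of ring A.

Step 11
Reactants: 15 (R)-3-((tert-butyldimethylsilyl)oxy)-2,2-dimethylcyclopentan-1-one
Product: 16 (R)-4-((tert-butyldimethylsilyl)oxy)-5,5-dimethylcyclopent-2-en-1-one
Conditions: 2-iodoxybenzoic acid (IBX), DMSO/toluene, 70 °C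
Reagents that add atoms: none
Why: IBX dehydrogenation of the ketone proceeds through its enol, and only the C6 methylene can enolize because the other α-carbon (C9) is quaternary, so a single enone should result.

Step 12
Reactants: 16 (R)-4-((tert-butyldimethylsilyl)oxy)-5,5-dimethylcyclopent-2-en-1-one
Product: 17 (R)-4-((tert-butyldimethylsilyl)oxy)-2-iodo-5,5-dimethylcyclopent-2-en-1-one
Conditions: I2, pyridine, CH2Cl2, 0 °C to rt
Reagents that add atoms: iodine, II
Why: α-Iodination of the enone (reversible pyridine addition at the β-carbon, iodination of the enolate, elimination of pyridine) puts the halogen on C6, the carbon that later carries C10.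

Step 13
Reactants: 17 (R)-4-((tert-butyldimethylsilyl)oxy)-2-iodo-5,5-dimethylcyclopent-2-en-1-one
Product: 18 (1R,4R)-4-((tert-butyldimethylsilyl)oxy)-2-iodo-5,5-dimethyl-1-vinylcyclopent-2-en-1-ol
Conditions: CH2=CHMgBr, THF, −78 °C; then H2O
Reagents that add atoms: vinylmagnesium bromide, C=C[Mg]Br
Why: Grignard 1,2-addition to the non-enolizable ketone should occur on the ring face opposite the C8 silyloxy group, which sets the tertiary carbinol C5 with its oxygen cis to the C8 oxygen.

Step 14
Reactants: 18 (1R,4R)-4-((tert-butyldimethylsilyl)oxy)-2-iodo-5,5-dimethyl-1-vinylcyclopent-2-en-1-ol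
Product: 19 triethylsilyl ether of 18
Conditions: Et3SiOTf, 2,6-lutidine, CH2Cl2, −78 to 0 °C
Reagents that add atoms: triethylsilyl trifluoromethanesulfonate, CC[Si](CC)(CC)OS(=O)(=O)C(F)(F)F
Why: The silyl triflate silylates the hindered tertiary alcohol, which removes the acidic proton before lithiation and blocks retro-aldol chemistry of the later β-oxy ketone.

Step 15
Reactants: 19 triethylsilyl ether of 18; 12 (2S,3R)-2-(3-(benzyloxy)propyl)-2,3-dimethylpent-4-enal
Product: 21 C10 allylic alcohol (both C10 epimers), via cyclopentenyllithium 20 (not isolated)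
Conditions: t-BuLi (2.1 equiv), Et2O, −78 °C; then 12, −78 °C; then H2O
Reagents that add atoms: none
Why: Iodine–lithium exchange gives the cyclopentenyllithium, which adds to the non-enolizable neopentyl aldehyde to form the C6–C10 bond; the new carbinol center is removed by oxidation in step 16.

Step 16
Reactants: 21 C10 allylic alcohol
Product: 22 cross-conjugated enone (C10 ketone)
Conditions: Dess–Martin periodinane (DMP), CH2Cl2, rt
Reagents that add atoms: none
Why: Dess–Martin oxidation of the hindered allylic alcohol should give the enone without touching the silyl ethers or the two vinyl groups.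

Step 17
Reactants: 22 cross-conjugated enone
Product: 23 bicyclic dienone (ring B closed; C3=C4 and C6=C7)
Conditions: second-generation Grubbs catalyst (10 mol%), toluene, 80 °C
Reagents that add atoms: none
Why: Ring-closing metathesis of the two terminal vinyl groups closes the seven-membered ring B at C3=C4 with loss of ethylene; the trisubstituted, conjugated C6=C7 bond should not take part.

Step 18
Reactants: 23 bicyclic dienone
Product: 24 trans-fused hydroazulenone primary alcohol
Conditions: H2 (1–3 atm), Pd/C, EtOAc, rt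
Reagents that add atoms: none
Why: Heterogeneous hydrogenation saturates C3=C4 and the enone C6=C7 and cleaves the benzyl ether; both allylic positions of C6=C7 (C5 and C8) carry a bulky silyloxy group on the same ring face, so hydrogen should add from the opposite face and place C6–H anti to the C5 oxygen (trans ring fusion).

Step 19
Reactants: 24 trans-fused hydroazulenone primary alcohol
Product: 25 side-chain aldehyde (C14 = CHO)
Conditions: DMP, CH2Cl2, rt
Reagents that add atoms: none
Why: Dess–Martin oxidation of the primary alcohol to the aldehyde; the hindered C10 ketone and the silyl ethers are unaffected.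

Step 20
Reactants: 25 side-chain aldehyde
Product: 26 C14 carbinol carrying CH2OCH2OMe (both C14 epimers)
Conditions: Bu3SnCH2OCH2OMe, n-BuLi, THF, −78 °C; then 25, −78 °C; then H2O
Reagents that add atoms: tributyl[(methoxymethoxy)methyl]stannane, CCCC[Sn](CCCC)(CCCC)COCOC
Why: Tin–lithium exchange gives the α-alkoxymethyllithium, which should add to the aldehyde much faster than to the C10 ketone flanked by C11 and C6; this one reagent brings in C17, the ring oxygen and the O–CH2–O carbon (C16) needed for the key step.

Step 21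
Reactants: 26 C14 carbinol
Product: 27 α-(methoxymethoxy) ketone (C14 = C=O)
Conditions: DMP, CH2Cl2, rt
Reagents that add atoms: none
Why: Dess–Martin oxidation gives the α-alkoxy ketone and removes the carbinol stereocenter formed as a mixture in step 20.

Step 22
Reactants: 27 α-(methoxymethoxy) ketone
Product: 30 2-methoxy-2,5-dihydrofuran acetal (both C16 epimers), via diazoalkene 28 (not isolated), via alkylidene carbene 29 (not isolated)
Conditions: Me3SiCHN2, n-BuLi, THF, −78 °C; then 27, −78 to 0 °C; then H2O
Reagents that add atoms: (trimethylsilyl)diazomethane, C[Si](C)(C)C=[N+]=[N-]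
Why: Me3SiC(Li)N2 adds to the unhindered C14 ketone, the adduct loses Me3SiOLi in a Peterson-type elimination to give diazoalkene 28, and loss of N2 gives alkylidene carbene 29 centred on the new carbon C15, which inserts into a C16–H bond of the O–CH2–O group to form the C15–C16 bond. The closest known reaction type is the conversion of α-alkoxy ketones into 2,5-dihydrofurans with lithiated trimethylsilyldiazomethane, including insertions into acetal (anomeric) C–H bonds. The one ring closed is the 2,5-dihydrofuran (the butenolide ring at the lactol-ether level), formed by a concerted 1,5 C–H insertion through a five-membered transition state, so that ketone plus one carbon becomes the ring in a formal [4+1] annulation. The only new stereocenter is the acetal carbon C16, which is not controlled and need not be, because step 23 turns it into the lactone carbonyl. The step needs chemoselectivity for C14=O over C10=O, secured by the quaternary C11 and the ring-fusion C6 that flank C10, and site selectivity of the insertion, secured because C11 carries no hydrogen so that the C16 hydrogens are the only 1,5 C–H bonds, while 1,2-alkyl shift to an alkyne is slow for a dialkyl-substituted carbene. The silyl ether on the C5 oxygen prevents alkoxide formation, so the β-oxy ketone should not open by retro-aldol cleavage under the basic conditions, and the low temperature and single equivalent of base should leave C6 unepimerized.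

Step 23
Reactants: 30 2-methoxy-2,5-dihydrofuran acetal
Product: 31 butenolide bis(silyl ether)
Conditions: [C5H5NH][CrO3Cl] (pyridinium chlorochromate), 4 Å molecular sieves, CH2Cl2, rt
Reagents that add atoms: pyridinium chlorochromate, [O-][Cr](=O)(=O)Cl.c1cc[nH+]cc1
Why: Chromium-based oxidation of a cyclic allylic acetal to the α,β-unsaturated lactone converts the acetal carbon C16 into the lactone carbonyl with loss of methanol, under non-aqueous conditions that should leave the silyl ethers in place.

Step 24
Reactants: 31 butenolide bis(silyl ether)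
Product: 32 target compound
Conditions: HF (48% aq.), MeCN, 0 °C to rt
Reagents that add atoms: none
Why: Fluoride-assisted cleavage of both silyl ethers under acidic, non-basic conditions should free the C5 and C8 hydroxyl groups without retro-aldol opening of the β-hydroxy ketone and without touching any stereocenter.

**Compound list**

1 | (S)-5-(hydroxymethyl)furan-2(5H)-one | O=C1O[C@H](CO)C=C1 | starting material
2 | (S)-5-(((tert-butyldiphenylsilyl)oxy)methyl)furan-2(5H)-one | O=C1O[C@H](CO[Si](c2ccccc2)(c2ccccc2)C(C)(C)C)C=C1 | intermediate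
3 | (4S,5S)-5-(((tert-butyldiphenylsilyl)oxy)methyl)-4-methyldihydrofuran-2(3H)-one | O=C1O[C@H](CO[Si](c2ccccc2)(c2ccccc2)C(C)(C)C)[C@@H](C)C1 | intermediate
4 | lithium enolate of 3 | [Li]OC1=C[C@H](C)[C@@H](CO[Si](c2ccccc2)(c2ccccc2)C(C)(C)C)O1 | intermediate (not isolated)
5 | (3S,4S,5S)-5-(((tert-butyldiphenylsilyl)oxy)methyl)-3,4-dimethyldihydrofuran-2(3H)-one | O=C1O[C@H](CO[Si](c2ccccc2)(c2ccccc2)C(C)(C)C)[C@@H](C)[C@@H]1C | intermediate
6 | benzyl 3-iodopropyl ether | ICCCOCc1ccccc1 | starting material
7 | lithium enolate of 5 | [Li]OC1=C(C)[C@H](C)[C@@H](CO[Si](c2ccccc2)(c2ccccc2)C(C)(C)C)O1 | intermediate (not isolated)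
8 | (3S,4S,5S)-3-(3-(benzyloxy)propyl)-5-(((tert-butyldiphenylsilyl)oxy)methyl)-3,4-dimethyldihydrofuran-2(3H)-one | O=C1O[C@H](CO[Si](c2ccccc2)(c2ccccc2)C(C)(C)C)[C@@H](C)[C@]1(C)CCCOCc1ccccc1 | intermediate
9 | (3S,4S,5S)-3-(3-(benzyloxy)propyl)-5-(hydroxymethyl)-3,4-dimethyldihydrofuran-2(3H)-one | O=C1O[C@H](CO)[C@@H](C)[C@]1(C)CCCOCc1ccccc1 | intermediate
10 | (3S,4S,5S)-3-(3-(benzyloxy)propyl)-5-(iodomethyl)-3,4-dimethyldihydrofuran-2(3H)-one | O=C1O[C@H](CI)[C@@H](C)[C@]1(C)CCCOCc1ccccc1 | intermediate
11 | (3S,4S,5S)-3-(3-(benzyloxy)propyl)-5-(iodomethyl)-3,4-dimethyltetrahydrofuran-2-ol (anomer mixture) | OC1O[C@H](CI)[C@@H](C)[C@]1(C)CCCOCc1ccccc1 | intermediate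
12 | (2S,3R)-2-(3-(benzyloxy)propyl)-2,3-dimethylpent-4-enal | O=C[C@@](C)(CCCOCc1ccccc1)[C@H](C)C=C | intermediate
13 | 2,2-dimethylcyclopentane-1,3-dione | O=C1CCC(=O)C1(C)C | starting material
14 | (R)-3-hydroxy-2,2-dimethylcyclopentan-1-one | O=C1CC[C@@H](O)C1(C)C | intermediate
15 | (R)-3-((tert-butyldimethylsilyl)oxy)-2,2-dimethylcyclopentan-1-one | O=C1CC[C@@H](O[Si](C)(C)C(C)(C)C)C1(C)C | intermediate
16 | (R)-4-((tert-butyldimethylsilyl)oxy)-5,5-dimethylcyclopent-2-en-1-one | O=C1C=C[C@@H](O[Si](C)(C)C(C)(C)C)C1(C)C | intermediate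
17 | (R)-4-((tert-butyldimethylsilyl)oxy)-2-iodo-5,5-dimethylcyclopent-2-en-1-one | O=C1C(I)=C[C@@H](O[Si](C)(C)C(C)(C)C)C1(C)C | intermediate
18 | (1R,4R)-4-((tert-butyldimethylsilyl)oxy)-2-iodo-5,5-dimethyl-1-vinylcyclopent-2-en-1-ol (C5–OH cis to C8–OTBS) | C=C[C@]1(O)C(I)=C[C@@H](O[Si](C)(C)C(C)(C)C)C1(C)C | intermediate
19 | triethylsilyl ether of 18 (ring A vinyl iodide) | C=C[C@]1(O[Si](CC)(CC)CC)C(I)=C[C@@H](O[Si](C)(C)C(C)(C)C)C1(C)C | intermediate
20 | cyclopentenyllithium from 19 (Li on C6) | C=C[C@]1(O[Si](CC)(CC)CC)C([Li])=C[C@@H](O[Si](C)(C)C(C)(C)C)C1(C)C | intermediate (not isolated)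
21 | allylic alcohol: ring A cyclopentene (C6=C7) with C5(OTES)(vinyl), C8–OTBS, C9Me2; C6 carries CH(OH) (C10, both epimers)–C11(Me)[(CH2)3OBn]–C2H(Me)–CH=CH2 | C=C[C@]1(O[Si](CC)(CC)CC)C(=C[C@@H](O[Si](C)(C)C(C)(C)C)C1(C)C)C(O)[C@@](C)(CCCOCc1ccccc1)[C@H](C)C=C | intermediate
22 | cross-conjugated enone (C10 ketone of 21) | C=C[C@]1(O[Si](CC)(CC)CC)C(=C[C@@H](O[Si](C)(C)C(C)(C)C)C1(C)C)C(=O)[C@@](C)(CCCOCc1ccccc1)[C@H](C)C=C | intermediate
23 | bicyclic dienone: ring B closed, C3=C4 and C6=C7, C5–OTES, C8–OTBS, 3-(benzyloxy)propyl on C11 | C[C@@H]1C=C[C@]2(O[Si](CC)(CC)CC)C(=C[C@@H](O[Si](C)(C)C(C)(C)C)C2(C)C)C(=O)[C@@]1(C)CCCOCc1ccccc1 | intermediate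
24 | trans-fused hydroazulenone with C6–H set and (CH2)3OH on C11 | C[C@@H]1CC[C@]2(O[Si](CC)(CC)CC)[C@H](C[C@@H](O[Si](C)(C)C(C)(C)C)C2(C)C)C(=O)[C@@]1(C)CCCO | intermediate
25 | side-chain aldehyde (C14 = CHO) | C[C@@H]1CC[C@]2(O[Si](CC)(CC)CC)[C@H](C[C@@H](O[Si](C)(C)C(C)(C)C)C2(C)C)C(=O)[C@@]1(C)CCC=O | intermediate
26 | C14 carbinol, C14H(OH)–CH2OCH2OMe (both epimers) | C[C@@H]1CC[C@]2(O[Si](CC)(CC)CC)[C@H](C[C@@H](O[Si](C)(C)C(C)(C)C)C2(C)C)C(=O)[C@@]1(C)CCC(O)COCOC | intermediate
27 | α-(methoxymethoxy) ketone, C14(=O)–CH2OCH2OMe | C[C@@H]1CC[C@]2(O[Si](CC)(CC)CC)[C@H](C[C@@H](O[Si](C)(C)C(C)(C)C)C2(C)C)C(=O)[C@@]1(C)CCC(=O)COCOC | intermediate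
28 | diazoalkene (C14=C15=N2) | C[C@@H]1CC[C@]2(O[Si](CC)(CC)CC)[C@H](C[C@@H](O[Si](C)(C)C(C)(C)C)C2(C)C)C(=O)[C@@]1(C)CCC(COCOC)=C=[N+]=[N-] | intermediate (not isolated)
29 | alkylidene carbene (divalent C15) | C[C@@H]1CC[C@]2(O[Si](CC)(CC)CC)[C@H](C[C@@H](O[Si](C)(C)C(C)(C)C)C2(C)C)C(=O)[C@@]1(C)CCC(COCOC)=[C] | intermediate (not isolated)
30 | 4-substituted 2-methoxy-2,5-dihydrofuran (acetal epimers) bis(silyl ether) | C[C@@H]1CC[C@]2(O[Si](CC)(CC)CC)[C@H](C[C@@H](O[Si](C)(C)C(C)(C)C)C2(C)C)C(=O)[C@@]1(C)CCC1=CC(OC)OC1 | intermediate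
31 | butenolide bis(silyl ether) (C5–OTES, C8–OTBS) | C[C@@H]1CC[C@]2(O[Si](CC)(CC)CC)[C@H](C[C@@H](O[Si](C)(C)C(C)(C)C)C2(C)C)C(=O)[C@@]1(C)CCC1=CC(=O)OC1 | intermediate
32 | target compound | C[C@@H]1CC[C@]2(O)[C@H](C[C@@H](O)C2(C)C)C(=O)[C@@]1(C)CCC1=CC(=O)OC1 | target

**Step count and risks**

Total step count: 24. Longest linear sequence: 18 steps (steps 1–8, then 15–24).

Steps most likely to fail:

Step 18. Risk: hydrogen may be delivered to the wrong face of the C6=C7 bond, because ring B crowds the face opposite the silyloxy groups, or the doubly allylic C5–O bond may undergo hydrogenolysis. The fallback sets out from 23 and comes back at 24. Luche reduction (NaBH4, CeCl3, MeOH, −40 °C) of the C10 ketone would give the C10 allylic alcohol F1, the epimer whose hydroxyl lies on the face where C6–H is needed; the other epimer is returned to 23 with DMP. Hydroxyl-directed homogeneous hydrogenation with [Ir(cod)(PCy3)(py)]PF6 under H2 in CH2Cl2 should then deliver hydrogen to C6 from the hydroxyl-bearing face and also saturate C3=C4, giving the saturated C10 alcohol F2. DMP oxidation would give the benzyl-protected saturated ketone F3, and hydrogenolysis of the benzyl ether (H2, Pd/C), now with no olefin left, returns to 24.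

Step 22. Risk: the basic diazomethyl anion may enolize the C14 ketone, or the carbene may be diverted by attack of an acetal oxygen lone pair or by 1,2-shift instead of C–H insertion. The fallback sets out from 27 and comes back at 31, so step 23 is then not needed. The methoxymethyl ether would be cleaved with Me2BBr (CH2Cl2, −78 °C, silyl ethers retained) to give the α-hydroxy ketone F4. Heating F4 with the Bestmann ylide Ph3P=C=C=O (toluene, 90 °C) should acylate the hydroxyl group and close the butenolide by intramolecular Wittig olefination of the C14 ketone, giving 31.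

Step 23. Risk: ionization of the allylic acetal followed by loss of a C17 proton (aromatization to a furan) may outrun the oxidation. The fallback sets out from 30 and comes back at 31, and makes the aromatization the intended reaction. PPTS (cat.) in CH2Cl2 at rt would convert 30 into the 3-substituted furan F5. Sensitized photooxygenation (O2, hν, rose bengal, i-Pr2NEt, CH2Cl2, −78 °C), with base-induced opening of the endoperoxide at the unhindered α-position, should give the 4-substituted 5-hydroxybutenolide F6. NaBH4 (EtOH, 0 °C, then dilute acid) reduces the masked aldehyde and the hydroxy acid relactonizes to 31.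

Further compounds
F1 | step 18 | C10 allylic alcohol of dienone 23 (C10–OH cis to the C6–H to be installed) | C[C@@H]1C=C[C@]2(O[Si](CC)(CC)CC)C(=C[C@@H](O[Si](C)(C)C(C)(C)C)C2(C)C)[C@@H](O)[C@@]1(C)CCCOCc1ccccc1
F2 | step 18 | saturated trans-fused C10 alcohol, benzyl ether retained | C[C@@H]1CC[C@]2(O[Si](CC)(CC)CC)[C@H](C[C@@H](O[Si](C)(C)C(C)(C)C)C2(C)C)[C@@H](O)[C@@]1(C)CCCOCc1ccccc1
F3 | step 18 | saturated trans-fused C10 ketone, benzyl ether retained | C[C@@H]1CC[C@]2(O[Si](CC)(CC)CC)[C@H](C[C@@H](O[Si](C)(C)C(C)(C)C)C2(C)C)C(=O)[C@@]1(C)CCCOCc1ccccc1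
F4 | step 22 | α-hydroxy ketone (C14(=O)–CH2OH) | C[C@@H]1CC[C@]2(O[Si](CC)(CC)CC)[C@H](C[C@@H](O[Si](C)(C)C(C)(C)C)C2(C)C)C(=O)[C@@]1(C)CCC(=O)CO
F5 | step 23 | 3-substituted furan bis(silyl ether) | C[C@@H]1CC[C@]2(O[Si](CC)(CC)CC)[C@H](C[C@@H](O[Si](C)(C)C(C)(C)C)C2(C)C)C(=O)[C@@]1(C)CCc1ccoc1
F6 | step 23 | 4-substituted 5-hydroxyfuran-2(5H)-one bis(silyl ether) | C[C@@H]1CC[C@]2(O[Si](CC)(CC)CC)[C@H](C[C@@H](O[Si](C)(C)C(C)(C)C)C2(C)C)C(=O)[C@@]1(C)CCC1=CC(=O)OC1O
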